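Kuwanon A is cut through ring C at C3–C4 and O1–C8a. Ring C is a vinylogous ester whose ether oxygen O1 sits on C8a, ortho to the C4 carbonyl. The ring A oxygens on C5 and C7 lie ortho and para to the same carbonyl, so all three carbons can start as C–F. In one flask the enolate of a homoprenyl aryl ketone is C-aroylated by 2,4,6-trifluorobenzoyl chloride, and the diketone enolate then expels an ortho fluoride, closing ring C. The precursor is an 8-acyl-2,2-dimethylchromene that already holds ring B, C2, C3 and the prenyl chain. Its phenol is an allyl ether, so one neutral palladium step ends the route.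

Key step: step 5

Remark 1: the target has no stereocentre, and its only ring alkene (the chromene C=C) is cis by ring size, so no step has to control configuration.
Remark 2: the ring B phenol is carried as an allyl ether rather than an acetal ether. An acetal could be cleaved by the MgBr2/acid chloride pair of step 5 and would force an acidic last step next to the chromene and prenyl groups. The allyl group leaves together with the two ring A allyl ethers.
Remark 3 (assumption): in step 6 the C7 fluoride is taken to leave before the C5 fluoride; the order has no bearing on the product.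

Step 1
Reactants: 1 2,4-dihydroxyacetophenone
Product: 2 1-[2-hydroxy-4-(prop-2-en-1-yloxy)phenyl]ethan-1-one
Conditions: allyl bromide (1.05 equiv), K2CO3 (1.1 equiv), acetone, reflux
Reagents that add atoms: allyl bromide, C=CCBr
Why: Williamson ether synthesis: the 2-OH is hydrogen-bonded to the acetyl oxygen and is the weaker nucleophile, so one equivalent of allyl bromide with a mild carbonate base should alkylate only the free 4-OH.

Step 2
Reactants: 2 1-[2-hydroxy-4-(prop-2-en-1-yloxy)phenyl]ethan-1-one; 3 3-chloro-3-methylbut-1-yne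
Product: 4 1-{2-[(2-methylbut-3-yn-2-yl)oxy]-4-(prop-2-en-1-yloxy)phenyl}ethan-1-one
Conditions: 3 (1.5 equiv), CuCl2·2H2O (1 mol %), DBU (2 equiv), MeCN, Ar, 0 °C to rt
Reagents that add atoms: none
Why: Copper-catalysed propargylic etherification: DBU ionises the chelated phenol fully and the tertiary chloride reacts through a flat, copper-bound propargyl/allenylidene cation equivalent, so the crowded 2-oxygen can be captured at a temperature where the ether does not yet rearrange.

Step 3
Reactants: 4 1-{2-[(2-methylbut-3-yn-2-yl)oxy]-4-(prop-2-en-1-yloxy)phenyl}ethan-1-one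
Product: 6 1-[2,2-dimethyl-5-(prop-2-en-1-yloxy)-2H-chromen-8-yl]ethan-1-one, via ortho-allenylphenol 5 (not isolated)
Conditions: xylene, Ar, 130 °C
Reagents that add atoms: none
Why: Aromatic propargyl Claisen rearrangement: the [3,3] shift can end productively only at C3 because the other ortho carbon bears the acetyl group, allenylphenol 5 then passes through a 1,5-hydrogen shift and an oxa-6π electrocyclisation to the chromene, and the gem-dimethyl acceleration lets all this run well below the temperature at which the allyl aryl ether would begin its own Claisen rearrangement.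

Step 4
Reactants: 6 1-[2,2-dimethyl-5-(prop-2-en-1-yloxy)-2H-chromen-8-yl]ethan-1-one; 7 prenyl bromide (1-bromo-3-methylbut-2-ene)
Product: 9 1-[2,2-dimethyl-5-(prop-2-en-1-yloxy)-2H-chromen-8-yl]-5-methylhex-4-en-1-one, via lithium enolate 8 (not isolated)
Conditions: LiN(i-Pr)2 (LDA, 1.05 equiv), THF, −78 °C; then 7 (0.95 equiv), −78 °C to 0 °C
Reagents that add atoms: none
Why: Alkylation of a kinetic lithium enolate (SN2 on a primary allylic bromide): the methyl ketone has a single enolisable position, deprotonation is complete before the bromide is added, and keeping the bromide limiting at low temperature should hold back proton exchange and a second alkylation.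

Step 5
Reactants: 9 1-[2,2-dimethyl-5-(prop-2-en-1-yloxy)-2H-chromen-8-yl]-5-methylhex-4-en-1-one; 10 2,4,6-trifluorobenzoyl chloride
Product: 13 2-[2,2-dimethyl-5-(prop-2-en-1-yloxy)-2H-chromen-8-yl]-5,7-difluoro-3-(3-methylbut-2-en-1-yl)-4H-chromen-4-one, via bromomagnesium enolate 11 (not isolated), via 2-prenyl-1,3-diketone 12 (not isolated)
Conditions: MgBr2·OEt2 (2.5 equiv), i-Pr2NEt (3 equiv), 10 (1.2 equiv), CH2Cl2, 0 °C to rt; then evaporate, K2CO3 (5 equiv), MeCN, 80 °C
Reagents that add atoms: none
Why: MgBr2 binds the ketone oxygen together with the neighbouring chromene oxygen, so i-Pr2NEt can remove a proton from the future C3 and give the chelated enolate 11, which attacks acid chloride 10 through carbon (C3–C4) and is held as the magnesium diketonate of 12. After the change to K2CO3 in MeCN the freed enolate oxygen on C2 adds to C8a, giving a Meisenheimer anion whose charge is taken up by the ortho C4 carbonyl and eased inductively by the fluorines on C5 and C7 (both meta to the point of attack), and loss of fluoride forms O1–C8a. The closest known reaction type is the soft-enolisation acylation of ketones with acid chlorides, joined to the one-pot aroylation/intramolecular SNAr synthesis of 2,3-disubstituted chromones from 2-fluorobenzoyl chlorides. Ring C closes by a six-membered addition–elimination best counted as 6-endo-trig, because the C8a=C4a bond that accepts the electrons and relays them to C4=O lies inside the new ring, while the oxygen on C4 could only make a four-membered ring and does not compete. No stereocentre results, since the C3 centre of 12 is racemic, labile and becomes sp2. The step needs C- over O-acylation, secured by the tight magnesium chelate in a non-polar solvent, and a single closure site, secured by the two equivalent ortho fluorines of 10, and the allyl ether is inert to the Lewis acid, the acid chloride and the fluoride released.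

Step 6
Reactants: 13 2-[2,2-dimethyl-5-(prop-2-en-1-yloxy)-2H-chromen-8-yl]-5,7-difluoro-3-(3-methylbut-2-en-1-yl)-4H-chromen-4-one
Product: 15 2-[2,2-dimethyl-5-(prop-2-en-1-yloxy)-2H-chromen-8-yl]-3-(3-methylbut-2-en-1-yl)-5,7-bis(prop-2-en-1-yloxy)-4H-chromen-4-one, via 7-allyloxy-5-fluoro monoether 14 (not isolated)
Conditions: allyl alcohol (5 equiv), NaH (3.5 equiv), THF, 0 °C; then 13, NMP, rt to 70 °C
Reagents that add atoms: allyl alcohol (used as its sodium salt), C=CCO
Why: Twofold SNAr (addition–elimination): C7 is para and C5 ortho to the C4 carbonyl and fluoride is the best leaving group for this mechanism, so the para site should react first in the dipolar medium (14) and the ortho site on warming, while C2 is protected from the alkoxide by full substitution and by the electron-rich, twisted ring B.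

Step 7
Reactants: 15 2-[2,2-dimethyl-5-(prop-2-en-1-yloxy)-2H-chromen-8-yl]-3-(3-methylbut-2-en-1-yl)-5,7-bis(prop-2-en-1-yloxy)-4H-chromen-4-one
Product: 16 Kuwanon A, 5,7-dihydroxy-2-(5-hydroxy-2,2-dimethyl-2H-chromen-8-yl)-3-(3-methylbut-2-en-1-yl)-4H-chromen-4-one
Conditions: Pd(PPh3)4 (5 mol %), morpholine (15 equiv), THF, Ar, rt; pH 5 buffer work-up
Reagents that add atoms: none
Why: Tsuji–Trost-type deallylation: zerovalent palladium ionises the three unsubstituted allyl aryl ethers to π-allyl complexes that the large excess of morpholine intercepts before they can C-allylate ring A, the medium stays neutral so the prenyl group is untouched, and the chromene C–O bond is spared because it is tertiary and its alkene is disubstituted, endocyclic and conjugated, hence a poor ligand.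

Compound list
1 | 2,4-dihydroxyacetophenone | CC(=O)c1ccc(O)cc1O | starting material
2 | 1-[2-hydroxy-4-(prop-2-en-1-yloxy)phenyl]ethan-1-one | CC(=O)c1ccc(OCC=C)cc1O | intermediate
3 | 3-chloro-3-methylbut-1-yne | CC(C)(Cl)C#C | starting material
4 | 1-{2-[(2-methylbut-3-yn-2-yl)oxy]-4-(prop-2-en-1-yloxy)phenyl}ethan-1-one | CC(=O)c1ccc(OCC=C)cc1OC(C)(C)C#C | intermediate
5 | 1-[2-hydroxy-3-(3-methylbuta-1,2-dien-1-yl)-4-(prop-2-en-1-yloxy)phenyl]ethan-1-one (ortho-allenylphenol, not isolated) | CC(=O)c1ccc(OCC=C)c(C=C=C(C)C)c1O | intermediate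
6 | 1-[2,2-dimethyl-5-(prop-2-en-1-yloxy)-2H-chromen-8-yl]ethan-1-one | CC(=O)c1ccc(OCC=C)c2c1OC(C)(C)C=C2 | intermediate
7 | prenyl bromide (1-bromo-3-methylbut-2-ene) | CC(C)=CCBr | starting material
8 | lithium enolate of 6 (not isolated) | [Li+].[O-]C(=C)c1ccc(OCC=C)c2c1OC(C)(C)C=C2 | intermediate
9 | 1-[2,2-dimethyl-5-(prop-2-en-1-yloxy)-2H-chromen-8-yl]-5-methylhex-4-en-1-one | CC(C)=CCCC(=O)c1ccc(OCC=C)c2c1OC(C)(C)C=C2 | intermediate
10 | 2,4,6-trifluorobenzoyl chloride | O=C(Cl)c1c(F)cc(F)cc1F | starting material
11 | bromomagnesium enolate of 9 (not isolated; enolate geometry of no consequence) | CC(C)=CCC=C(O[Mg]Br)c1ccc(OCC=C)c2c1OC(C)(C)C=C2 | intermediate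
12 | 1-[2,2-dimethyl-5-(prop-2-en-1-yloxy)-2H-chromen-8-yl]-2-(3-methylbut-2-en-1-yl)-3-(2,4,6-trifluorophenyl)propane-1,3-dione (racemic, not isolated) | CC(C)=CCC(C(=O)c1ccc(OCC=C)c2c1OC(C)(C)C=C2)C(=O)c1c(F)cc(F)cc1F | intermediate
13 | 2-[2,2-dimethyl-5-(prop-2-en-1-yloxy)-2H-chromen-8-yl]-5,7-difluoro-3-(3-methylbut-2-en-1-yl)-4H-chromen-4-one | CC(C)=CCc1c(-c2ccc(OCC=C)c3c2OC(C)(C)C=C3)oc2cc(F)cc(F)c2c1=O | intermediate
14 | 2-[2,2-dimethyl-5-(prop-2-en-1-yloxy)-2H-chromen-8-yl]-5-fluoro-3-(3-methylbut-2-en-1-yl)-7-(prop-2-en-1-yloxy)-4H-chromen-4-one (not isolated) | CC(C)=CCc1c(-c2ccc(OCC=C)c3c2OC(C)(C)C=C3)oc2cc(OCC=C)cc(F)c2c1=O | intermediate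
15 | 2-[2,2-dimethyl-5-(prop-2-en-1-yloxy)-2H-chromen-8-yl]-3-(3-methylbut-2-en-1-yl)-5,7-bis(prop-2-en-1-yloxy)-4H-chromen-4-one | CC(C)=CCc1c(-c2ccc(OCC=C)c3c2OC(C)(C)C=C3)oc2cc(OCC=C)cc(OCC=C)c2c1=O | intermediate
16 | Kuwanon A | CC(C)=CCc1c(-c2ccc(O)c3c2OC(C)(C)C=C3)oc2cc(O)cc(O)c2c1=O | target

Total step count: 7. Longest linear sequence: 7 steps (1 to 16).

Steps most likely to fail

Step 5. Acylation may take place at the enolate oxygen instead of carbon, or soft enolisation of the crowded ketone may be too slow to compete with decay of the acid chloride. The fallback sets out from 9 and comes back at 12. The lithium enolate of 9 (LiN(i-Pr)2, THF, −78 °C) is added to commercial 2,4,6-trifluorobenzaldehyde, an electrophile that can only bond to carbon. This should give the β-hydroxy ketone 1-[2,2-dimethyl-5-(prop-2-en-1-yloxy)-2H-chromen-8-yl]-2-[hydroxy(2,4,6-trifluorophenyl)methyl]-5-methylhex-4-en-1-one F1 as a diastereomer mixture whose two centres are erased later. Dess–Martin periodinane in CH2Cl2 oxidises it to diketone 12, now isolated, and K2CO3 in MeCN at 80 °C closes 12 to 13 as in the second half of step 5.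

Step 2. Etherification of the hydrogen-bonded, doubly flanked phenol may remain incomplete while the tertiary chloride is lost by elimination. The fallback sets out from 2 and comes back at 6, bypassing the propargyl ether. Phenol 2 is heated with commercial 1,1-diethoxy-3-methylbut-2-ene and catalytic 3-picoline in p-xylene at reflux, with removal of ethanol. Acetal exchange at the phenol oxygen, loss of ethanol, sigmatropic transfer of the C5 unit to C3 (the only free ortho carbon) and oxa-6π closure deliver the chromene directly. This condensation is known to tolerate electron-poor phenols. No compound outside the list is made (F0).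

Step 6. The sequence may stall after the first displacement, because the new ether oxygen enriches ring A, or the alkoxide may add to C2 and open ring C. The fallback sets out from 9 and comes back at 15, placing the ring A oxygens before ring closure.
- Commercial 5-fluororesorcinol is bis-allylated (allyl bromide, K2CO3, acetone, reflux) to 1-fluoro-3,5-bis(prop-2-en-1-yloxy)benzene F2.
- Vilsmeier–Haack formylation (POCl3, DMF), para to one ether and ortho to the other, gives 2-fluoro-4,6-bis(prop-2-en-1-yloxy)benzaldehyde F3.
- Pinnick oxidation (NaClO2, NaH2PO4, 2-methylbut-2-ene, t-BuOH/H2O) gives 2-fluoro-4,6-bis(prop-2-en-1-yloxy)benzoic acid F4.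
- Oxalyl chloride with catalytic DMF gives 2-fluoro-4,6-bis(prop-2-en-1-yloxy)benzoyl chloride F5.
- Under the acylation conditions of step 5, ketone 9 and this chloride give the diketone 1-[2,2-dimethyl-5-(prop-2-en-1-yloxy)-2H-chromen-8-yl]-3-[2-fluoro-4,6-bis(prop-2-en-1-yloxy)phenyl]-2-(3-methylbut-2-en-1-yl)propane-1,3-dione F6.
- Its single ortho fluoride, activated only by the carbonyl, is displaced intramolecularly at higher temperature (K2CO3, NMP, 110 °C) to give 15.

Further compounds
F1 | step 5 | 1-[2,2-dimethyl-5-(prop-2-en-1-yloxy)-2H-chromen-8-yl]-2-[hydroxy(2,4,6-trifluorophenyl)methyl]-5-methylhex-4-en-1-one (racemic diastereomer mixture) | CC(C)=CCC(C(=O)c1ccc(OCC=C)c2c1OC(C)(C)C=C2)C(O)c1c(F)cc(F)cc1F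
F0 | step 2 | none | none
F2 | step 6 | 1-fluoro-3,5-bis(prop-2-en-1-yloxy)benzene | C=CCOc1cc(F)cc(OCC=C)c1
F3 | step 6 | 2-fluoro-4,6-bis(prop-2-en-1-yloxy)benzaldehyde | O=Cc1c(F)cc(OCC=C)cc1OCC=C
F4 | step 6 | 2-fluoro-4,6-bis(prop-2-en-1-yloxy)benzoic acid | OC(=O)c1c(F)cc(OCC=C)cc1OCC=C
F5 | step 6 | 2-fluoro-4,6-bis(prop-2-en-1-yloxy)benzoyl chloride | O=C(Cl)c1c(F)cc(OCC=C)cc1OCC=C
F6 | step 6 | 1-[2,2-dimethyl-5-(prop-2-en-1-yloxy)-2H-chromen-8-yl]-3-[2-fluoro-4,6-bis(prop-2-en-1-yloxy)phenyl]-2-(3-methylbut-2-en-1-yl)propane-1,3-dione (racemic) | CC(C)=CCC(C(=O)c1ccc(OCC=C)c2c1OC(C)(C)C=C2)C(=O)c1c(F)cc(OCC=C)cc1OCC=C
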